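**Plan**

- Retrosynthetic cuts, in order: the four O-protecting groups; the acyl–aryl bond C4–C4a of ring C, giving an (S)-3-aryl-3-aryloxypropanoic acid; the benzylic ether bond O1–C2, giving 2,4-diprenylphloroglucinol and an (R)-β-hydroxy ester; the C2–C3 bond (acetate aldol); the three aryl–prenyl bonds.
- Forward: rings A and B are bought as phloroglucinol and 2,4-dihydroxybenzaldehyde and C-prenylated. The C3–C4 unit is built on ring B, the ether O1–C2 joins the two halves, and ring C is closed last.
- Enabling feature: ring A is a 2,4-diprenylphloroglucinol unit with one unsubstituted carbon (the future C4a). It lies ortho to O1 and O5 and para to O7, and O1–C2–C3 holds it in six-ring distance of the carboxyl carbon C4.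
- Stereochemistry: C2 is set as the (R)-carbinol by catalytic asymmetric transfer hydrogenation and inverted to (S) in the Mitsunobu etherification. The 4'-acetate (non-donating) and the 2'-MOM ether (cannot migrate) guard the benzylic C–O bond, and no base is used after ring closure.

Key step: step 10

Remark: the target is read as the (2S)-flavanone; prenyl = 3-methylbut-2-en-1-yl, MOM = methoxymethyl; reagents without a number are ordinary catalogue chemicals.

**Step 1**
Reactants: 1 phloroglucinol; 2 prenyl bromide
Product: 3 2,4-diprenylphloroglucinol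
Conditions: 2 (2.0 equiv), KOH (2.0 equiv), H2O, 0 °C → rt; dilute HCl; SiO2
Reagents that add atoms: none
Why: C-alkylation of the ambident phloroglucinol dianion in water should put two prenyl groups on two different ring carbons; a modest yield is expected, and mono-, tri- and gem-prenylated by-products would be removed by chromatography.

**Step 2**
Reactants: 4 2,4-dihydroxybenzaldehyde; 2 prenyl bromide
Product: 5 2,4-dihydroxy-3-prenylbenzaldehyde
Conditions: 2 (1.1 equiv), KOH (1.1 equiv), H2O, 0 °C → rt; dilute HCl; SiO2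
Reagents that add atoms: none
Why: the same aqueous phenoxide C-prenylation should favour C3, the carbon between the two oxygens; the 5-prenyl and O-prenyl isomers would be separated.

**Step 3**
Reactants: 5 2,4-dihydroxy-3-prenylbenzaldehyde
Product: 6 4-acetoxy-2-hydroxy-3-prenylbenzaldehyde
Conditions: Ac2O (1.05 equiv), pyridine, CH2Cl2, −10 → 0 °C
Reagents that add atoms: acetic anhydride CC(=O)OC(C)=O
Why: chemoselective O-acylation; the 2-OH is held in a hydrogen bond to the aldehyde, so the 4-OH should react, and the acetate turns the para-oxygen from a donor into a weakly withdrawing group.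

**Step 4**
Reactants: 6 4-acetoxy-2-hydroxy-3-prenylbenzaldehyde
Product: 7 4-acetoxy-2-(methoxymethoxy)-3-prenylbenzaldehyde
Conditions: MOMCl (2.5 equiv), i-Pr2NEt (3 equiv), CH2Cl2, 0 °C → rt
Reagents that add atoms: chloromethyl methyl ether COCCl
Why: O-alkylation (MOM protection) of the chelated phenol; an acetal is chosen here because an ortho ester could migrate to the later benzylic hydroxyl.

**Step 5**
Reactants: 7 4-acetoxy-2-(methoxymethoxy)-3-prenylbenzaldehyde
Product: 9 allyl 3-[4-acetoxy-2-(methoxymethoxy)-3-prenylphenyl]-3-oxopropanoate, via racemic aldol adduct 8 (not isolated)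
Conditions: allyl acetate, LDA, THF, −78 °C; add 7; AcOH quench at −78 °C; crude, then Dess–Martin periodinane, NaHCO3, CH2Cl2, 0 °C
Reagents that add atoms: allyl acetate C=CCOC(C)=O
Why: lithium ester enolate aldol addition (the aldehyde should react far faster than the aryl acetate at −78 °C) followed by Dess–Martin oxidation gives the β-keto ester.

**Step 6**
Reactants: 9 allyl 3-[4-acetoxy-2-(methoxymethoxy)-3-prenylphenyl]-3-oxopropanoate
Product: 10 allyl (3R)-3-[4-acetoxy-2-(methoxymethoxy)-3-prenylphenyl]-3-hydroxypropanoate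
Conditions: RuCl(p-cymene)[(R,R)-TsDPEN] (1 mol %), HCO2H/Et3N (5:2), EtOAc, 30 °C
Reagents that add atoms: none
Why: Noyori–Ikariya asymmetric transfer hydrogenation of an aryl β-keto ester; the (R,R)-ligand should deliver hydride to the face that gives the (R)-carbinol (aryl/arene CH–π control), and alkenes and esters are not touched.

**Step 7**
Reactants: 10 allyl (3R)-3-[4-acetoxy-2-(methoxymethoxy)-3-prenylphenyl]-3-hydroxypropanoate; 3 2,4-diprenylphloroglucinol
Product: 11 allyl (3S)-3-[4-acetoxy-2-(methoxymethoxy)-3-prenylphenyl]-3-[3,5-dihydroxy-2,4-diprenylphenoxy]propanoate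
Conditions: 3 (3 equiv, excess to be recovered), PPh3, DIAD (slow addition), toluene–THF, −20 → 20 °C
Reagents that add atoms: none
Why: Mitsunobu etherification, SN2 with inversion (R → S) at the benzylic carbon; the phenolic OH flanked by H and one prenyl should react in preference to the OH between two prenyl groups, the excess of 3 limits double etherification, and the 4-acetoxy ring disfavours an SN1 pathway.

**Step 8**
Reactants: 11 allyl (3S)-3-[4-acetoxy-2-(methoxymethoxy)-3-prenylphenyl]-3-[3,5-dihydroxy-2,4-diprenylphenoxy]propanoate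
Product: 12 allyl (3S)-3-[4-acetoxy-2-(methoxymethoxy)-3-prenylphenyl]-3-[3,5-bis(methoxymethoxy)-2,4-diprenylphenoxy]propanoate
Conditions: MOMCl (4 equiv), i-Pr2NEt (5 equiv), Bu4NI (cat.), CH2Cl2, 0 °C → rt
Reagents that add atoms: chloromethyl methyl ether COCCl
Why: MOM protection of both ring-A phenols keeps ring A electron-rich, excludes O-acylation in the ring closure, and the weak amine base cannot trigger β-elimination of the aryloxy group.

**Step 9**
Reactants: 12 allyl (3S)-3-[4-acetoxy-2-(methoxymethoxy)-3-prenylphenyl]-3-[3,5-bis(methoxymethoxy)-2,4-diprenylphenoxy]propanoate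
Product: 13 (3S)-3-[4-acetoxy-2-(methoxymethoxy)-3-prenylphenyl]-3-[3,5-bis(methoxymethoxy)-2,4-diprenylphenoxy]propanoic acid
Conditions: Pd(PPh3)4 (5 mol %), N-methylaniline (2 equiv), THF, rt; pH 4 work-up
Reagents that add atoms: none
Why: Tsuji–Trost deallylation; the π-allyl palladium is trapped by the aniline under neutral conditions, so the aryl acetate, the MOM acetals and the β-aryloxy acid (no E1cB) should stay intact.

**Step 10**
Reactants: 13 (3S)-3-[4-acetoxy-2-(methoxymethoxy)-3-prenylphenyl]-3-[3,5-bis(methoxymethoxy)-2,4-diprenylphenoxy]propanoic acid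
Product: 15 (2S)-2-[4-acetoxy-2-(methoxymethoxy)-3-prenylphenyl]-5,7-bis(methoxymethoxy)-6,8-diprenylchroman-4-one, via mixed trifluoroacetic anhydride 14 (not isolated)
Conditions: TFAA (1.2 equiv), 2,6-di-tert-butyl-4-methylpyridine (2.5 equiv), CH2Cl2 (0.01 M), −40 → 0 °C; aq NaHCO3
Reagents that add atoms: none
Why: Exchange of the acid with TFAA gives the mixed anhydride 14, whose acyl carbon (C4) is attacked by the only unsubstituted carbon of ring A (the future C4a, ortho to O1 and O5, para to O7); the arenium ion then loses its proton to the hindered pyridine to give the aryl ketone. The closest known reaction type is the intramolecular Friedel–Crafts acylation of 3-aryloxypropanoic acids to chroman-4-ones through mixed trifluoroacetic anhydrides. Ring C closes in a 6-exo-trig mode at the acyl carbon, with the ether oxygen O1 as tether. No stereocentre is formed; C2 should be carried through unchanged because the medium stays buffered, the 4'-acetoxy group withholds the para-oxygen donation that would let the C2–O1 bond ionise, and no base strong enough for β-elimination is present. The step needs site selectivity for the ring-A C–H over the prenyl alkenes, over the prenyl-bearing ortho carbon (ipso attack) and over C6' of ring B (indanone closure); this is secured by the three oxygens that converge on the one free carbon of ring A, by proton loss being possible only there, and by ring B having no oxygen ortho or para to C6'.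

**Step 11**
Reactants: 15 (2S)-2-[4-acetoxy-2-(methoxymethoxy)-3-prenylphenyl]-5,7-bis(methoxymethoxy)-6,8-diprenylchroman-4-one
Product: 16 (2S)-2-(2,4-dihydroxy-3-prenylphenyl)-5,7-dihydroxy-6,8-diprenylchroman-4-one (target)
Conditions: 3 M HCl in MeOH–THF, 40 °C, stopped at full conversion
Reagents that add atoms: none
Why: acid-catalysed acetal methanolysis of the three MOM ethers and transesterification of the aryl acetate in one operation; an acidic medium is chosen because base would open the flavanone by retro-oxa-Michael reaction and racemise C2.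

**Compound list**

1 | phloroglucinol | Oc1cc(O)cc(O)c1 | starting material
2 | prenyl bromide (1-bromo-3-methylbut-2-ene) | CC(C)=CCBr | starting material
3 | 2,4-diprenylphloroglucinol | CC(C)=CCc1c(O)cc(O)c(CC=C(C)C)c1O | intermediate
4 | 2,4-dihydroxybenzaldehyde | O=Cc1ccc(O)cc1O | starting material
5 | 2,4-dihydroxy-3-prenylbenzaldehyde | O=Cc1ccc(O)c(CC=C(C)C)c1O | intermediate
6 | 4-acetoxy-2-hydroxy-3-prenylbenzaldehyde | CC(=O)Oc1ccc(C=O)c(O)c1CC=C(C)C | intermediate
7 | 4-acetoxy-2-(methoxymethoxy)-3-prenylbenzaldehyde | COCOc1c(C=O)ccc(OC(C)=O)c1CC=C(C)C | intermediate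
8 | allyl 3-[4-acetoxy-2-(methoxymethoxy)-3-prenylphenyl]-3-hydroxypropanoate, racemic | C=CCOC(=O)CC(O)c1ccc(OC(C)=O)c(CC=C(C)C)c1OCOC | intermediate
9 | allyl 3-[4-acetoxy-2-(methoxymethoxy)-3-prenylphenyl]-3-oxopropanoate | C=CCOC(=O)CC(=O)c1ccc(OC(C)=O)c(CC=C(C)C)c1OCOC | intermediate
10 | allyl (3R)-3-[4-acetoxy-2-(methoxymethoxy)-3-prenylphenyl]-3-hydroxypropanoate | C=CCOC(=O)C[C@@H](O)c1ccc(OC(C)=O)c(CC=C(C)C)c1OCOC | intermediate
11 | allyl (3S)-3-[4-acetoxy-2-(methoxymethoxy)-3-prenylphenyl]-3-[3,5-dihydroxy-2,4-diprenylphenoxy]propanoate | C=CCOC(=O)C[C@H](Oc1cc(O)c(CC=C(C)C)c(O)c1CC=C(C)C)c1ccc(OC(C)=O)c(CC=C(C)C)c1OCOC | intermediate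
12 | allyl (3S)-3-[4-acetoxy-2-(methoxymethoxy)-3-prenylphenyl]-3-[3,5-bis(methoxymethoxy)-2,4-diprenylphenoxy]propanoate | C=CCOC(=O)C[C@H](Oc1cc(OCOC)c(CC=C(C)C)c(OCOC)c1CC=C(C)C)c1ccc(OC(C)=O)c(CC=C(C)C)c1OCOC | intermediate
13 | (3S)-3-[4-acetoxy-2-(methoxymethoxy)-3-prenylphenyl]-3-[3,5-bis(methoxymethoxy)-2,4-diprenylphenoxy]propanoic acid | OC(=O)C[C@H](Oc1cc(OCOC)c(CC=C(C)C)c(OCOC)c1CC=C(C)C)c1ccc(OC(C)=O)c(CC=C(C)C)c1OCOC | intermediate
14 | mixed anhydride of 13 with trifluoroacetic acid | O=C(C[C@H](Oc1cc(OCOC)c(CC=C(C)C)c(OCOC)c1CC=C(C)C)c1ccc(OC(C)=O)c(CC=C(C)C)c1OCOC)OC(=O)C(F)(F)F | intermediate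
15 | (2S)-2-[4-acetoxy-2-(methoxymethoxy)-3-prenylphenyl]-5,7-bis(methoxymethoxy)-6,8-diprenylchroman-4-one | CC(=O)Oc1ccc([C@@H]2CC(=O)c3c(OCOC)c(CC=C(C)C)c(OCOC)c(CC=C(C)C)c3O2)c(OCOC)c1CC=C(C)C | intermediate
16 | (2S)-2-(2,4-dihydroxy-3-prenylphenyl)-5,7-dihydroxy-6,8-diprenylchroman-4-one | CC(C)=CCc1c(O)ccc([C@@H]2CC(=O)c3c(O)c(CC=C(C)C)c(O)c(CC=C(C)C)c3O2)c1O | target

**Summary**

Total step count: 11. Longest linear sequence: 10 (steps 2–11).

**Steps most likely to fail**

Step 7. The coupling may fail through etherification at the wrong phenolic oxygen (the hindered one between the prenyl groups) or at two oxygens, and through β-elimination of the activated alcohol to the cinnamate. The fallback differentiates the nucleophile by protecting groups before the coupling instead of relying on sterics during it. It sets out from 3: silylation of the two unhindered hydroxyls (TBSCl, imidazole, DMF, 0 °C) should give 3,5-bis(tert-butyldimethylsilyloxy)-2,6-diprenylphenol F1. The remaining hindered hydroxyl would be converted into its MOM ether (MOMCl, i-Pr2NEt, Bu4NI) to give 1,5-bis(tert-butyldimethylsilyloxy)-3-(methoxymethoxy)-2,4-diprenylbenzene F2. Buffered fluoride (TBAF, AcOH, THF) would then release 5-(methoxymethoxy)-4,6-diprenylbenzene-1,3-diol F3, whose two free hydroxyls are equivalent. Mitsunobu coupling of F3 (in excess) with 10 at −20 °C in toluene should give allyl (3S)-3-[4-acetoxy-2-(methoxymethoxy)-3-prenylphenyl]-3-[5-hydroxy-3-(methoxymethoxy)-2,4-diprenylphenoxy]propanoate F4, and MOMCl/i-Pr2NEt brings the sequence back to 12.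

Step 10. The buffered mixed anhydride may ionise too slowly. If acid is allowed to build up instead, the MOM acetals may be lost, prenyl alkenes protonated, the C2–O1 bond ionised, or the 2'-MOM oxygen acylated (lactonisation). The fallback changes the way the electrophile is made, from reversible anhydride exchange to irreversible halide abstraction under strictly aprotic conditions. It sets out from 13: 1-chloro-N,N,2-trimethylpropenylamine (CH2Cl2, 0 °C) should give the acid chloride F5 without release of HCl. Silver triflate with 2,6-di-tert-butyl-4-methylpyridine at −78 °C would convert it into the acyl triflate F6, which should close onto the ring-A carbon at low temperature and return the route at 15.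

Step 11. Protic acid may cyclise a prenyl group onto a neighbouring free phenol (chroman formation) and may erode the configuration at C2 by reversible ring opening. The fallback replaces Brønsted-acid methanolysis by two mechanistically different, near-neutral cleavages. It sets out from 15: ZnBr2 with n-PrSH (CH2Cl2, 0 °C, short contact) should remove the three MOM groups by Lewis acid/thiol transfer to give (2S)-2-(4-acetoxy-2-hydroxy-3-prenylphenyl)-5,7-dihydroxy-6,8-diprenylchroman-4-one F7. A lipase (Candida antarctica lipase B, n-BuOH, MTBE, 30 °C) would then transfer the aryl acetate to butanol and arrive at 16.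

**Further compounds**

F1 | step 7 | 3,5-bis(tert-butyldimethylsilyloxy)-2,6-diprenylphenol | CC(C)(C)[Si](C)(C)Oc1cc(O[Si](C)(C)C(C)(C)C)c(CC=C(C)C)c(O)c1CC=C(C)C
F2 | step 7 | 1,5-bis(tert-butyldimethylsilyloxy)-3-(methoxymethoxy)-2,4-diprenylbenzene | CC(C)(C)[Si](C)(C)Oc1cc(O[Si](C)(C)C(C)(C)C)c(CC=C(C)C)c(OCOC)c1CC=C(C)C
F3 | step 7 | 5-(methoxymethoxy)-4,6-diprenylbenzene-1,3-diol | Oc1cc(O)c(CC=C(C)C)c(OCOC)c1CC=C(C)C
F4 | step 7 | allyl (3S)-3-[4-acetoxy-2-(methoxymethoxy)-3-prenylphenyl]-3-[5-hydroxy-3-(methoxymethoxy)-2,4-diprenylphenoxy]propanoate | C=CCOC(=O)C[C@H](Oc1cc(O)c(CC=C(C)C)c(OCOC)c1CC=C(C)C)c1ccc(OC(C)=O)c(CC=C(C)C)c1OCOC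
F5 | step 10 | (3S)-3-[4-acetoxy-2-(methoxymethoxy)-3-prenylphenyl]-3-[3,5-bis(methoxymethoxy)-2,4-diprenylphenoxy]propanoyl chloride | ClC(=O)C[C@H](Oc1cc(OCOC)c(CC=C(C)C)c(OCOC)c1CC=C(C)C)c1ccc(OC(C)=O)c(CC=C(C)C)c1OCOC
F6 | step 10 | mixed anhydride of 13 with trifluoromethanesulfonic acid (acyl triflate) | O=C(C[C@H](Oc1cc(OCOC)c(CC=C(C)C)c(OCOC)c1CC=C(C)C)c1ccc(OC(C)=O)c(CC=C(C)C)c1OCOC)OS(=O)(=O)C(F)(F)F
F7 | step 11 | (2S)-2-(4-acetoxy-2-hydroxy-3-prenylphenyl)-5,7-dihydroxy-6,8-diprenylchroman-4-one | CC(=O)Oc1ccc([C@@H]2CC(=O)c3c(O)c(CC=C(C)C)c(O)c(CC=C(C)C)c3O2)c(O)c1CC=C(C)C
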